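**Strategy**

The arene is grown from the chain instead of being coupled to it. Resorcinol carbon C5 is the carboxyl carbon of (9Z,17S)-17-hydroxyoctadec-9-enoic acid; C4, C3, C2, C1 and C6 come from three acetate units whose terminal carboxyl is finally lost. A Z-selective Wittig reaction assembles the protected acid and a dianion acylation turns it into the precursor, an open-chain diketo-dioxinone. One base-mediated aldol condensation then joins the dioxinone α-carbon to the chain-bearing ketone, closing and aromatising the benzene ring. It exploits the meta relationship of the two phenolic C–O bonds (C1, C3) to the alkyl-bearing C5, the polyketide oxygenation pattern of the ring.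

Key step: step 13

Remark: the acetal carbon of the tetrahydropyranyl ethers 2, 4, 5 and 6 and the transient carbinol carbon of 21 are stereorandom (both epimers are carried together); neither centre survives into the product.

**Route**

Step 1
Reactants: 1 6-bromohexan-1-ol
Product: 2 2-[(6-bromohexyl)oxy]tetrahydro-2H-pyran
Conditions: 3,4-dihydro-2H-pyran, PPTS (cat.), CH2Cl2, rt
Reagents that add atoms: 3,4-dihydro-2H-pyran, C1=COCCC1
Why: Acid-catalysed addition of the alcohol to the enol ether (tetrahydropyranylation) masks the hydroxyl so that the bromide can be turned into a Grignard reagent.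

Step 2
Reactants: 2 2-[(6-bromohexyl)oxy]tetrahydro-2H-pyran; 3 (S)-propylene oxide [(2S)-2-methyloxirane]
Product: 5 (2S)-9-[(tetrahydro-2H-pyran-2-yl)oxy]nonan-2-ol, via Grignard reagent 4 (not isolated)
Conditions: Mg, THF, 45 °C; then CuI (10 mol %), 3, THF, −30 to 0 °C; aq. NH4Cl
Reagents that add atoms: none
Why: Magnesium insertion into the primary C–Br bond and CuI-catalysed SN2 opening of the terminal epoxide at its unsubstituted CH2 (Grignard–epoxide alkylation) should form the chain, and because the C–O bond at the stereocentre is never broken the S configuration of 3 is carried over unchanged.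

Step 3
Reactants: 5 (2S)-9-[(tetrahydro-2H-pyran-2-yl)oxy]nonan-2-ol
Product: 6 tert-butyldimethyl({(2S)-9-[(tetrahydro-2H-pyran-2-yl)oxy]nonan-2-yl}oxy)silane
Conditions: TBSCl, imidazole, DMF, rt
Reagents that add atoms: tert-butyldimethylsilyl chloride, CC(C)(C)[Si](C)(C)Cl
Why: Imidazole-promoted silylation of the secondary alcohol installs a group that should withstand the ylide, amide and enolate bases used later and is orthogonal to the acid-labile acetal.

Step 4
Reactants: 6 tert-butyldimethyl({(2S)-9-[(tetrahydro-2H-pyran-2-yl)oxy]nonan-2-yl}oxy)silane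
Product: 7 (8S)-8-[(tert-butyldimethylsilyl)oxy]nonan-1-ol
Conditions: PPTS (cat.), EtOH, 50 °C
Reagents that add atoms: none
Why: Mild pyridinium-catalysed transacetalisation to ethanol should remove the tetrahydropyranyl group, while the hindered secondary silyl ether is not solvolysed at this acidity.

Step 5
Reactants: 7 (8S)-8-[(tert-butyldimethylsilyl)oxy]nonan-1-ol
Product: 8 {[(2S)-9-bromononan-2-yl]oxy}(tert-butyl)dimethylsilane
Conditions: CBr4, PPh3, CH2Cl2, 0 °C
Reagents that add atoms: carbon tetrabromide, BrC(Br)(Br)Br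
Why: The Appel reaction converts the primary alcohol through its alkoxyphosphonium ion into the bromide by SN2 displacement under near-neutral conditions that the silyl ether tolerates.

Step 6
Reactants: 8 {[(2S)-9-bromononan-2-yl]oxy}(tert-butyl)dimethylsilane
Product: 9 {(8S)-8-[(tert-butyldimethylsilyl)oxy]nonyl}triphenylphosphonium bromide
Conditions: PPh3, MeCN, reflux
Reagents that add atoms: triphenylphosphine, c1ccc(cc1)P(c1ccccc1)c1ccccc1
Why: SN2 quaternisation of triphenylphosphine by the unhindered primary bromide should give the Wittig salt without touching the remote stereocentre.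

Step 7
Reactants: 10 monomethyl azelate (9-methoxy-9-oxononanoic acid)
Product: 11 methyl 9-hydroxynonanoate
Conditions: BH3·THF, THF, −15 °C to rt; then MeOH
Reagents that add atoms: none
Why: Borane reduces the free carboxylic acid through its acyloxyborane much faster than it attacks the methyl ester, so the half-ester should be reduced chemoselectively.

Step 8
Reactants: 11 methyl 9-hydroxynonanoate
Product: 12 methyl 9-oxononanoate
Conditions: TEMPO (cat.), PhI(OAc)2, CH2Cl2, rt
Reagents that add atoms: none
Why: TEMPO-catalysed oxoammonium oxidation with PhI(OAc)2 as terminal oxidant takes the primary alcohol to the aldehyde and stops there in the absence of water.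

Step 9
Reactants: 9 {(8S)-8-[(tert-butyldimethylsilyl)oxy]nonyl}triphenylphosphonium bromide; 12 methyl 9-oxononanoate
Product: 14 methyl (9Z,17S)-17-[(tert-butyldimethylsilyl)oxy]octadec-9-enoate, via phosphorus ylide 13 (not isolated)
Conditions: NaN(SiMe3)2, THF, −78 to 0 °C; then 12, −78 °C to rt
Reagents that add atoms: none
Why: Wittig olefination of the unstabilised ylide under lithium-free conditions proceeds through the kinetically favoured cis-oxaphosphetane and should give the Z-alkene, the ylide attacking the aldehyde far faster than the ester.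

Step 10
Reactants: 14 methyl (9Z,17S)-17-[(tert-butyldimethylsilyl)oxy]octadec-9-enoate
Product: 15 (9Z,17S)-17-[(tert-butyldimethylsilyl)oxy]-N-methoxy-N-methyloctadec-9-enamide
Conditions: MeNH(OMe)·HCl, i-PrMgCl, THF, −20 to 0 °C; aq. NH4Cl
Reagents that add atoms: N,O-dimethylhydroxylamine hydrochloride, CNOC.Cl
Why: The magnesium amide formed from the hydroxylamine salt and i-PrMgCl converts the methyl ester directly into the Weinreb amide by acyl substitution, and the chelated product resists further addition.

Step 11
Reactants: 16 2,2,6-trimethyl-4H-1,3-dioxin-4-one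
Product: 18 2,2-dimethyl-6-(2-oxopropyl)-4H-1,3-dioxin-4-one, via lithium dienolate 17 (not isolated)
Conditions: LiN(SiMe3)2, THF, −78 °C; then AcCl, −78 °C; aq. NH4Cl
Reagents that add atoms: acetyl chloride, CC(=O)Cl
Why: Vinylogous deprotonation of the 6-methyl group gives the dienolate, which is C-acylated at its terminal carbon by acetyl chloride (Claisen-type acylation) to give the keto-dioxinone.

Step 12
Reactants: 18 2,2-dimethyl-6-(2-oxopropyl)-4H-1,3-dioxin-4-one; 15 (9Z,17S)-17-[(tert-butyldimethylsilyl)oxy]-N-methoxy-N-methyloctadec-9-enamide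
Product: 20 6-[(12Z,20S)-20-[(tert-butyldimethylsilyl)oxy]-2,4-dioxohenicos-12-en-1-yl]-2,2-dimethyl-4H-1,3-dioxin-4-one, via dilithium dianion 19 (not isolated)
Conditions: LiN(i-Pr)2 (2 equiv per 18, 18 in excess), THF, −78 °C; then 15, −78 to −40 °C; aq. NH4Cl
Reagents that add atoms: none
Why: Double deprotonation gives a dianion whose last-formed, methyl-derived carbanion attacks the Weinreb amide in a Claisen-type acylation, the stable tetrahedral chelate preventing over-addition and collapsing to the 1,3-diketone on work-up.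

Step 13
Reactants: 20 6-[(12Z,20S)-20-[(tert-butyldimethylsilyl)oxy]-2,4-dioxohenicos-12-en-1-yl]-2,2-dimethyl-4H-1,3-dioxin-4-one
Product: 22 7-hydroxy-5-[(8Z,16S)-16-[(tert-butyldimethylsilyl)oxy]heptadec-8-en-1-yl]-2,2-dimethyl-4H-benzo[d][1,3]dioxin-4-one, via cyclic aldol adduct 21 (not isolated)
Conditions: Et3N, CH2Cl2, 0 °C to rt
Reagents that add atoms: none
Why: Triethylamine enolises the doubly activated methylene between the dioxinone and the adjacent ketone, and the resulting vinylogous enolate attacks the distal, chain-bearing ketone through the dioxinone α-carbon (polyketide C2 to C7), after which loss of water and enolisation of the remaining ketone give the phenol. The closest known reaction type is the biomimetic intramolecular aldol cycloaromatisation of diketo-dioxinones (masked 3,5,7-triketo esters) to isopropylidene-protected β-resorcylates. The one ring closed is the six-membered carbocycle, formed in a 6-(enolexo)-exo-trig aldol mode and pulled through by aromatisation. No lasting stereocentre is created, since the tertiary carbinol of 21 is eliminated, and the remote S silyloxy centre and the Z-olefin take no part. The step needs C-cyclisation and not O-cyclisation to a 4-pyranone or Claisen closure to an acylphloroglucinol; the dioxinone ties up the carboxyl terminus so that it cannot serve as an acyl acceptor, and the mild amine base at or below room temperature favours the reversible aldol pathway that irreversible dehydration then drives forward.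

Step 14
Reactants: 22 7-hydroxy-5-[(8Z,16S)-16-[(tert-butyldimethylsilyl)oxy]heptadec-8-en-1-yl]-2,2-dimethyl-4H-benzo[d][1,3]dioxin-4-one
Product: 24 5-[(8Z,16S)-16-[(tert-butyldimethylsilyl)oxy]heptadec-8-en-1-yl]benzene-1,3-diol, via resorcylic acid 23 (not isolated)
Conditions: KOH (aq. 4 M), 1,4-dioxane, 100 °C, argon; then aq. HCl to pH 3, 0 °C
Reagents that add atoms: none
Why: Hydroxide opens the acylal-type lactone with loss of acetone, and the resulting 6-alkyl-β-resorcylate, an aromatised β-keto acid, should undergo protodecarboxylation by ipso-protonation of the electron-rich ring on heating (alkaline saponification–decarboxylation of alkylresorcylates); partial loss of the silyl ether here would be harmless.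

Step 15
Reactants: 24 5-[(8Z,16S)-16-[(tert-butyldimethylsilyl)oxy]heptadec-8-en-1-yl]benzene-1,3-diol
Product: 25 Hansfordiol E, 5-[(8Z,16S)-16-hydroxyheptadec-8-en-1-yl]benzene-1,3-diol
Conditions: HCl (1% in MeOH), 0 °C to rt
Reagents that add atoms: none
Why: Acid-catalysed methanolysis should cleave the secondary silyl ether while the isolated Z-olefin, the resorcinol and the S carbinol, whose C–O bond is not broken, stay unchanged.

**Compound list**

1 | 6-bromohexan-1-ol | OCCCCCCBr | starting material
2 | 2-[(6-bromohexyl)oxy]tetrahydro-2H-pyran | BrCCCCCCOC1CCCCO1 | intermediate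
3 | (S)-propylene oxide, (2S)-2-methyloxirane | C[C@H]1CO1 | starting material
4 | {6-[(tetrahydro-2H-pyran-2-yl)oxy]hexyl}magnesium bromide (formed in the flask) | Br[Mg]CCCCCCOC1CCCCO1 | intermediate
5 | (2S)-9-[(tetrahydro-2H-pyran-2-yl)oxy]nonan-2-ol | C[C@H](O)CCCCCCCOC1CCCCO1 | intermediate
6 | tert-butyldimethyl({(2S)-9-[(tetrahydro-2H-pyran-2-yl)oxy]nonan-2-yl}oxy)silane | C[C@H](O[Si](C)(C)C(C)(C)C)CCCCCCCOC1CCCCO1 | intermediate
7 | (8S)-8-[(tert-butyldimethylsilyl)oxy]nonan-1-ol | C[C@H](O[Si](C)(C)C(C)(C)C)CCCCCCCO | intermediate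
8 | {[(2S)-9-bromononan-2-yl]oxy}(tert-butyl)dimethylsilane | C[C@H](O[Si](C)(C)C(C)(C)C)CCCCCCCBr | intermediate
9 | {(8S)-8-[(tert-butyldimethylsilyl)oxy]nonyl}triphenylphosphonium bromide | C[C@H](O[Si](C)(C)C(C)(C)C)CCCCCCC[P+](c1ccccc1)(c1ccccc1)c1ccccc1.[Br-] | intermediate
10 | monomethyl azelate, 9-methoxy-9-oxononanoic acid | COC(=O)CCCCCCCC(=O)O | starting material
11 | methyl 9-hydroxynonanoate | COC(=O)CCCCCCCCO | intermediate
12 | methyl 9-oxononanoate | COC(=O)CCCCCCCC=O | intermediate
13 | {(8S)-8-[(tert-butyldimethylsilyl)oxy]nonylidene}triphenylphosphorane (formed in the flask) | C[C@H](O[Si](C)(C)C(C)(C)C)CCCCCCC=P(c1ccccc1)(c1ccccc1)c1ccccc1 | intermediate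
14 | methyl (9Z,17S)-17-[(tert-butyldimethylsilyl)oxy]octadec-9-enoate | COC(=O)CCCCCCC/C=C\CCCCCC[C@H](C)O[Si](C)(C)C(C)(C)C | intermediate
15 | (9Z,17S)-17-[(tert-butyldimethylsilyl)oxy]-N-methoxy-N-methyloctadec-9-enamide | CON(C)C(=O)CCCCCCC/C=C\CCCCCC[C@H](C)O[Si](C)(C)C(C)(C)C | intermediate
16 | 2,2,6-trimethyl-4H-1,3-dioxin-4-one | CC1=CC(=O)OC(C)(C)O1 | starting material
17 | lithium dienolate of 16, lithium 2,2-dimethyl-6-methylidene-1,3-dioxin-4-olate (formed in the flask) | C=C1C=C(O[Li])OC(C)(C)O1 | intermediate
18 | 2,2-dimethyl-6-(2-oxopropyl)-4H-1,3-dioxin-4-one | CC(=O)CC1=CC(=O)OC(C)(C)O1 | intermediate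
19 | dilithium dianion of 18, drawn as the bis-enolate (formed in the flask) | C=C(O[Li])C=C1C=C(O[Li])OC(C)(C)O1 | intermediate
20 | 6-[(12Z,20S)-20-[(tert-butyldimethylsilyl)oxy]-2,4-dioxohenicos-12-en-1-yl]-2,2-dimethyl-4H-1,3-dioxin-4-one | CC1(C)OC(=O)C=C(CC(=O)CC(=O)CCCCCCC/C=C\CCCCCC[C@H](C)O[Si](C)(C)C(C)(C)C)O1 | intermediate
21 | 5-hydroxy-5-[(8Z,16S)-16-[(tert-butyldimethylsilyl)oxy]heptadec-8-en-1-yl]-2,2-dimethyl-5,6-dihydro-4H-benzo[d][1,3]dioxine-4,7(8H)-dione, both carbinol epimers (formed in the flask) | CC1(C)OC(=O)C2=C(O1)CC(=O)CC2(O)CCCCCCC/C=C\CCCCCC[C@H](C)O[Si](C)(C)C(C)(C)C | intermediate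
22 | 7-hydroxy-5-[(8Z,16S)-16-[(tert-butyldimethylsilyl)oxy]heptadec-8-en-1-yl]-2,2-dimethyl-4H-benzo[d][1,3]dioxin-4-one | CC1(C)OC(=O)c2c(CCCCCCC/C=C\CCCCCC[C@H](C)O[Si](C)(C)C(C)(C)C)cc(O)cc2O1 | intermediate
23 | 2,4-dihydroxy-6-[(8Z,16S)-16-[(tert-butyldimethylsilyl)oxy]heptadec-8-en-1-yl]benzoic acid (formed in the flask) | C[C@H](O[Si](C)(C)C(C)(C)C)CCCCCC/C=C\CCCCCCCc1cc(O)cc(O)c1C(=O)O | intermediate
24 | 5-[(8Z,16S)-16-[(tert-butyldimethylsilyl)oxy]heptadec-8-en-1-yl]benzene-1,3-diol | C[C@H](O[Si](C)(C)C(C)(C)C)CCCCCC/C=C\CCCCCCCc1cc(O)cc(O)c1 | intermediate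
25 | Hansfordiol E, 5-[(8Z,16S)-16-hydroxyheptadec-8-en-1-yl]benzene-1,3-diol | C[C@H](O)CCCCCC/C=C\CCCCCCCc1cc(O)cc(O)c1 | target

**Step count**

Total step count: 15 steps.
Longest linear sequence: 12 steps (steps 1 to 6, 9, 10, 12 to 15).

**Steps most likely to fail**

Step 12 (dianion acylation). Proton transfer between the dianion and the product or the amide, or O-acylation, may quench the reaction before the C–C bond forms, and the diketo-dioxinone may cyclise prematurely during purification. The fallback replaces the acylation by an aldol addition followed by oxidation and sets out from Weinreb amide 15. Reduction with i-Bu2AlH (THF, −78 °C) should give (9Z,17S)-17-[(tert-butyldimethylsilyl)oxy]octadec-9-enal F1. Addition of dianion 19 to this aldehyde at −78 °C should give 6-[(12Z,20S)-20-[(tert-butyldimethylsilyl)oxy]-4-hydroxy-2-oxohenicos-12-en-1-yl]-2,2-dimethyl-4H-1,3-dioxin-4-one F2. Oxidation of its carbinol with Dess–Martin periodinane (NaHCO3, CH2Cl2) comes back to the route at 20.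

Step 13 (cycloaromatisation). The enolate may close through oxygen to a 4-pyranone, the aldol adduct may stall before dehydration, or the dioxinone may fragment thermally. The fallback performs the same ring closure on the open-chain triketo ester and sets out from 20. Heating in toluene (110 °C) with methanol should cause retro-[4+2] loss of acetone to the acylketene (15Z,23S)-23-[(tert-butyldimethylsilyl)oxy]-3,5,7-trioxotetracosa-1,15-dien-1-one F3. Methanol traps it in the flask as methyl (15Z,23S)-23-[(tert-butyldimethylsilyl)oxy]-3,5,7-trioxotetracos-15-enoate F4. Cs2CO3 in MeOH followed by dilute HCl should cyclise and aromatise this ester to methyl 2,4-dihydroxy-6-[(8Z,16S)-16-[(tert-butyldimethylsilyl)oxy]heptadec-8-en-1-yl]benzoate F5. Saponification and decarboxylation of this ester under the conditions of step 14 come back to the route at 24.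

Step 14 (hydrolysis and decarboxylation). Protodecarboxylation may remain incomplete in the alkaline medium, and the hot resorcinolate may be oxidised by traces of air. The fallback separates ester cleavage from decarboxylation under neutral conditions and sets out from 22. Sodium allyloxide (NaH, allyl alcohol, THF, 0 °C to rt) should open the benzodioxinone with loss of acetone to allyl 2,4-dihydroxy-6-[(8Z,16S)-16-[(tert-butyldimethylsilyl)oxy]heptadec-8-en-1-yl]benzoate F6. Pd(PPh3)4 (zerovalent palladium) with morpholine should remove the allyl group to give the free acid 23. Heating the acid in toluene at 110 °C decarboxylates it, and the route is rejoined at 24.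

Further compounds
F1 | step 12 | (9Z,17S)-17-[(tert-butyldimethylsilyl)oxy]octadec-9-enal | O=CCCCCCCC/C=C\CCCCCC[C@H](C)O[Si](C)(C)C(C)(C)C
F2 | step 12 | 6-[(12Z,20S)-20-[(tert-butyldimethylsilyl)oxy]-4-hydroxy-2-oxohenicos-12-en-1-yl]-2,2-dimethyl-4H-1,3-dioxin-4-one (both carbinol epimers) | CC1(C)OC(=O)C=C(CC(=O)CC(O)CCCCCCC/C=C\CCCCCC[C@H](C)O[Si](C)(C)C(C)(C)C)O1
F3 | step 13 | (15Z,23S)-23-[(tert-butyldimethylsilyl)oxy]-3,5,7-trioxotetracosa-1,15-dien-1-one (acylketene) | O=C=CC(=O)CC(=O)CC(=O)CCCCCCC/C=C\CCCCCC[C@H](C)O[Si](C)(C)C(C)(C)C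
F4 | step 13 | methyl (15Z,23S)-23-[(tert-butyldimethylsilyl)oxy]-3,5,7-trioxotetracos-15-enoate | COC(=O)CC(=O)CC(=O)CC(=O)CCCCCCC/C=C\CCCCCC[C@H](C)O[Si](C)(C)C(C)(C)C
F5 | step 13 | methyl 2,4-dihydroxy-6-[(8Z,16S)-16-[(tert-butyldimethylsilyl)oxy]heptadec-8-en-1-yl]benzoate | COC(=O)c1c(O)cc(O)cc1CCCCCCC/C=C\CCCCCC[C@H](C)O[Si](C)(C)C(C)(C)C
F6 | step 14 | allyl 2,4-dihydroxy-6-[(8Z,16S)-16-[(tert-butyldimethylsilyl)oxy]heptadec-8-en-1-yl]benzoate | C=CCOC(=O)c1c(O)cc(O)cc1CCCCCCC/C=C\CCCCCC[C@H](C)O[Si](C)(C)C(C)(C)C
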